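Fraxiresinol is numbered C1 (ring-fusion CH), C2 (guaiacyl-bearing), O3, C4, C5 (ring-fusion carbinol), C6 (syringyl-bearing), O7, C8; ring A is C1/C2/O3/C4/C5, ring B is C5/C6/O7/C8/C1. Everything rests on cutting C1–C5 and C6–O7. The feature used is that C1, which carries the C8–O7 arm, sits next to a fully substituted, oxygen-bearing C5 whose other neighbour C6 is benzylic. One titanium-catalysed operation on an epoxide (C1, C8, O7) tethered through C2–O3–C4 to an aryl enol silane (C5=C6) makes C1–C5 by radical cyclisation (ring A) and C6–O7 by oxidative closure (ring B), fixing C1, C5 and C6 from C2. The precursor is thus an aryl oxiranylmethyl ether of a silyl-enolised syringylmethyl ketone.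

Key step: step 8

Remark 1: the kinetic resolution in step 3 gives the erythro epoxy alcohol, so 5, 11 and 12 carry an (S)-oxirane carbon beside (R)-C2; that carbon becomes the planar C1 radical in step 8, so only C2 has to be defined.
Remark 2: the enol oxygen is protected as a triethylsilyl ether and the two phenols as tert-butyldimethylsilyl ethers; the smaller group eases attack at the fully substituted C5 and the exo placement of the syringyl ring, and it leaves the tertiary C5 oxygen under mild fluoride conditions.
Remark 3: homosyringic acid is assumed to be commercially available.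

Step 1
Reactants: 1 vanillin
Product: 2 4-(tert-butyldimethylsilyloxy)-3-methoxybenzaldehyde
Conditions: TBSCl, imidazole, DMF, rt
Reagents that add atoms: tert-butyldimethylsilyl chloride, CC(C)(C)[Si](C)(C)Cl
Why: Imidazole-promoted silyl ether protection masks the acidic phenol before the Grignard step and creates no stereocentre.

Step 2
Reactants: 2 4-(tert-butyldimethylsilyloxy)-3-methoxybenzaldehyde; 3 vinylmagnesium bromide
Product: 4 rac-1-[4-(tert-butyldimethylsilyloxy)-3-methoxyphenyl]prop-2-en-1-ol
Conditions: THF, −78 to 0 °C; then H2O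
Reagents that add atoms: none
Why: Grignard 1,2-addition of the vinyl nucleophile to the aldehyde gives the racemic allylic alcohol, whose carbinol centre (the later C2) is resolved in step 3.

Step 3
Reactants: 4 rac-1-[4-(tert-butyldimethylsilyloxy)-3-methoxyphenyl]prop-2-en-1-ol
Product: 5 (R)-[4-(tert-butyldimethylsilyloxy)-3-methoxyphenyl][(2S)-oxiran-2-yl]methanol (erythro)
Conditions: Ti(OiPr)4 (0.15 equiv), D-(−)-DIPT (0.2 equiv), TBHP (0.45 equiv), 4 Å MS, CH2Cl2, −20 °C
Reagents that add atoms: tert-butyl hydroperoxide, CC(C)(C)OO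
Why: In this Sharpless kinetic resolution the Ti(OiPr)4/D-(−)-DIPT catalyst should epoxidise the (S)-enantiomer of 4 much faster than the (R)-enantiomer and with erythro selectivity, so that stopping below half conversion selects the C2 configuration (descriptor R in 5 only because the oxirane carbon now outranks the aryl group) and sets the oxirane carbon as S by catalyst-controlled face selection, while unchanged (R)-4 is removed by chromatography.

Step 4
Reactants: 6 homosyringic acid
Product: 8 2-[4-(tert-butyldimethylsilyloxy)-3,5-dimethoxyphenyl]acetic acid, via bis-silylated silyl ester 7 (not isolated)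
Conditions: TBSCl (2.4 equiv), imidazole, DMF, rt; then AcOH/THF/H2O, rt
Reagents that add atoms: tert-butyldimethylsilyl chloride, CC(C)(C)[Si](C)(C)Cl
Why: Silylation of both the phenol and the carboxylic acid followed by mild aqueous acid, which hydrolyses only the labile silyl ester, leaves the aryl silyl ether that keeps the phenol out of the acid chloride and carbenoid chemistry.

Step 5
Reactants: 8 2-[4-(tert-butyldimethylsilyloxy)-3,5-dimethoxyphenyl]acetic acid
Product: 10 1-diazo-3-[4-(tert-butyldimethylsilyloxy)-3,5-dimethoxyphenyl]propan-2-one, via acid chloride 9 (not isolated)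
Conditions: (COCl)2, cat. DMF, CH2Cl2, 0 °C to rt, evaporate; then TMSCHN2 (1.5 equiv), THF/MeCN, 0 °C
Reagents that add atoms: trimethylsilyldiazomethane, C[Si](C)(C)C=[N+]=[N-]; oxalyl chloride, O=C(Cl)C(=O)Cl (chlorine of 9 only)
Why: Acid chloride formation and C-acylation of trimethylsilyldiazomethane with loss of chlorotrimethylsilane (Arndt–Eistert-type diazoketone synthesis) give the α-diazoketone without an amine base that could turn the arylacetyl chloride into a ketene.

Step 6
Reactants: 5 (R)-[4-(tert-butyldimethylsilyloxy)-3-methoxyphenyl][(2S)-oxiran-2-yl]methanol; 10 1-diazo-3-[4-(tert-butyldimethylsilyloxy)-3,5-dimethoxyphenyl]propan-2-one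
Product: 11 1-{(R)-[4-(tert-butyldimethylsilyloxy)-3-methoxyphenyl][(2S)-oxiran-2-yl]methoxy}-3-[4-(tert-butyldimethylsilyloxy)-3,5-dimethoxyphenyl]propan-2-one
Conditions: Rh2(OAc)4 (2 mol %), CH2Cl2, rt, slow addition of 10 (1.5 equiv) to 5
Reagents that add atoms: none
Why: O–H insertion of the Rh2(OAc)4-derived carbenoid (oxonium ylide, then proton shift) etherifies the hindered secondary alcohol under neutral conditions that leave the epoxide, the silyl ethers and the C2 stereocentre untouched, and slow addition of excess 10 to 5 favours insertion over attack of the carbenoid on the syringyl ring.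

Step 7
Reactants: 11 1-{(R)-[4-(tert-butyldimethylsilyloxy)-3-methoxyphenyl][(2S)-oxiran-2-yl]methoxy}-3-[4-(tert-butyldimethylsilyloxy)-3,5-dimethoxyphenyl]propan-2-one
Product: 12 (Z)-1-[4-(tert-butyldimethylsilyloxy)-3,5-dimethoxyphenyl]-3-{(R)-[4-(tert-butyldimethylsilyloxy)-3-methoxyphenyl][(2S)-oxiran-2-yl]methoxy}-2-(triethylsilyloxy)prop-1-ene
Conditions: TESOTf (1.3 equiv), Et3N (2.5 equiv), CH2Cl2, −78 to 0 °C
Reagents that add atoms: triethylsilyl trifluoromethanesulfonate, CC[Si](CC)(CC)OS(=O)(=O)C(F)(F)F
Why: Soft enolisation with silyl triflate and amine (enol silane formation) should occur at the benzylic C6 methylene, far more acidic than the alkoxy-substituted C4 methylene, and give the conjugated enol silane with the aryl group cis to the silyloxy group (Z), a geometry that step 8 erases in any case.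

Step 8
Reactants: 12 (Z)-1-[4-(tert-butyldimethylsilyloxy)-3,5-dimethoxyphenyl]-3-{(R)-[4-(tert-butyldimethylsilyloxy)-3-methoxyphenyl][(2S)-oxiran-2-yl]methoxy}-2-(triethylsilyloxy)prop-1-ene
Product: 13 (3R,3aS,6S,6aR)-3-[4-(tert-butyldimethylsilyloxy)-3,5-dimethoxyphenyl]-6-[4-(tert-butyldimethylsilyloxy)-3-methoxyphenyl]-3a-(triethylsilyloxy)tetrahydro-1H,3H-furo[3,4-c]furan (tris-silyl fraxiresinol; C1 R, C2 S, C5 S, C6 R)
Conditions: Cp2TiCl2 (20 mol %), Mn dust (40 mol %), THF (0.02 M), rt
Reagents that add atoms: none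
Why: Proposed new method: Cp2TiCl (trivalent titanium, formed from Cp2TiCl2 and Mn) should open the epoxide of 12 at C1–O7 to the secondary β-titanoxy radical, which adds 5-exo-trig to C5 of the enol silane (ring A) and leaves a C6 benzylic radical; this radical, made easy to oxidise by the para-silyloxy syringyl ring, should close onto the oxygen O7 held by tetravalent titanium (ring B, polar 5-exo-trig capture of a quinone-methide-like C6 centre) and return trivalent titanium, so that the step is a redox-neutral isomerisation. The closest known reaction types are the Cp2TiCl-mediated cyclisation of epoxy cinnamyl ethers to furofurans with benzylic C–O closure and titanium redox-relay catalysis, in which a benzylic radical closes onto a titanium-bound heteroatom; the oxygen-bearing acceptor carbon is the untested element. C1 is set by the chair-like 5-exo transition state, in which the C2 aryl group is pseudo-equatorial and C8 ends trans to it; C5 follows from the same transition state (C6 cis to C8, silyloxy group syn to H1), the only arrangement from which ring B can close cis-fused; C6 places the syringyl group on the convex (exo) face in the ionic closure. The step needs attack at C5 (5-exo) instead of C6 (6-endo), which the aryl group on C6 and the 3-oxa tether secure, and oxidative instead of reductive termination, which the low stationary concentration of trivalent titanium and the electron-rich ring secure, since a C6 carbanion would expel the C5 silyloxy group.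

Step 9
Reactants: 13 tris-silyl fraxiresinol
Product: 14 fraxiresinol
Conditions: TBAF (3.5 equiv), THF, 0 °C to rt; then AcOH
Reagents that add atoms: none
Why: Fluoride-mediated desilylation should cleave the two aryl silyl ethers and the tertiary triethylsilyl ether at or below room temperature, conditions under which the benzylic ether centres C2 and C6 are not ionised.

Compound list
1 | vanillin (4-hydroxy-3-methoxybenzaldehyde) | COc1cc(C=O)ccc1O | starting material
2 | 4-(tert-butyldimethylsilyloxy)-3-methoxybenzaldehyde | COc1cc(C=O)ccc1O[Si](C)(C)C(C)(C)C | intermediate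
3 | vinylmagnesium bromide | C=C[Mg]Br | starting material
4 | rac-1-[4-(tert-butyldimethylsilyloxy)-3-methoxyphenyl]prop-2-en-1-ol | COc1cc(C(O)C=C)ccc1O[Si](C)(C)C(C)(C)C | intermediate
5 | (R)-[4-(tert-butyldimethylsilyloxy)-3-methoxyphenyl][(2S)-oxiran-2-yl]methanol (erythro) | COc1cc([C@@H](O)[C@@H]2CO2)ccc1O[Si](C)(C)C(C)(C)C | intermediate
6 | homosyringic acid (4-hydroxy-3,5-dimethoxyphenylacetic acid) | COc1cc(CC(=O)O)cc(OC)c1O | starting material
7 | tert-butyldimethylsilyl 2-[4-(tert-butyldimethylsilyloxy)-3,5-dimethoxyphenyl]acetate | COc1cc(CC(=O)O[Si](C)(C)C(C)(C)C)cc(OC)c1O[Si](C)(C)C(C)(C)C | intermediate (not isolated)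
8 | 2-[4-(tert-butyldimethylsilyloxy)-3,5-dimethoxyphenyl]acetic acid | COc1cc(CC(=O)O)cc(OC)c1O[Si](C)(C)C(C)(C)C | intermediate
9 | 2-[4-(tert-butyldimethylsilyloxy)-3,5-dimethoxyphenyl]acetyl chloride | COc1cc(CC(Cl)=O)cc(OC)c1O[Si](C)(C)C(C)(C)C | intermediate (not isolated)
10 | 1-diazo-3-[4-(tert-butyldimethylsilyloxy)-3,5-dimethoxyphenyl]propan-2-one | COc1cc(CC(=O)C=[N+]=[N-])cc(OC)c1O[Si](C)(C)C(C)(C)C | intermediate
11 | 1-{(R)-[4-(tert-butyldimethylsilyloxy)-3-methoxyphenyl][(2S)-oxiran-2-yl]methoxy}-3-[4-(tert-butyldimethylsilyloxy)-3,5-dimethoxyphenyl]propan-2-one | COc1cc([C@@H](OCC(=O)Cc2cc(OC)c(O[Si](C)(C)C(C)(C)C)c(OC)c2)[C@@H]2CO2)ccc1O[Si](C)(C)C(C)(C)C | intermediate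
12 | (Z)-1-[4-(tert-butyldimethylsilyloxy)-3,5-dimethoxyphenyl]-3-{(R)-[4-(tert-butyldimethylsilyloxy)-3-methoxyphenyl][(2S)-oxiran-2-yl]methoxy}-2-(triethylsilyloxy)prop-1-ene (cascade precursor) | COc1cc([C@@H](OC/C(O[Si](CC)(CC)CC)=C/c2cc(OC)c(O[Si](C)(C)C(C)(C)C)c(OC)c2)[C@@H]2CO2)ccc1O[Si](C)(C)C(C)(C)C | intermediate
13 | (3R,3aS,6S,6aR)-3-[4-(tert-butyldimethylsilyloxy)-3,5-dimethoxyphenyl]-6-[4-(tert-butyldimethylsilyloxy)-3-methoxyphenyl]-3a-(triethylsilyloxy)tetrahydro-1H,3H-furo[3,4-c]furan (cascade product) | COc1cc([C@H]2OC[C@]3(O[Si](CC)(CC)CC)[C@@H](c4cc(OC)c(O[Si](C)(C)C(C)(C)C)c(OC)c4)OC[C@H]23)ccc1O[Si](C)(C)C(C)(C)C | intermediate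
14 | fraxiresinol, (3R,3aS,6S,6aR)-3-(4-hydroxy-3,5-dimethoxyphenyl)-6-(4-hydroxy-3-methoxyphenyl)-3,4,6,6a-tetrahydro-1H-furo[3,4-c]furan-3a-ol | COc1cc([C@H]2OC[C@]3(O)[C@@H](c4cc(OC)c(O)c(OC)c4)OC[C@H]23)ccc1O | target

Total step count: 9.
Longest linear sequence: 7 steps (1 → 2 → 4 → 5 → 11 → 12 → 13 → 14); the diazoketone branch (6 → 8 → 10) adds 2 steps.

Steps most likely to fail

Step 8 (proposed new method). The C6 benzylic radical may be reduced by trivalent titanium instead of closing onto O7, after which the C5 silyloxy group is lost by β-elimination. The titanium may also fail to turn over, or the C6–O7 closure may show poor facial selectivity. The fallback uses known reactions only, sets out from 5 and returns at 14; it introduces the C5 oxygen after the radical cyclisation instead of before it. 5 is O-alkylated with propargyl bromide (NaH, TBAI, THF, 0 °C) to the propargyl ether F1. 2,6-Dimethoxyphenol is iodinated at C4 (NIS, MeCN) to 4-iodo-2,6-dimethoxyphenol F2 and silylated (TBSCl, imidazole, DMF) to the aryl iodide F3. Sonogashira coupling of F1 with F3 (Pd(PPh3)2Cl2, CuI, Et3N, THF, rt) gives the aryl propargyl ether F4. Stoichiometric Cp2TiCl (from Cp2TiCl2 and Zn dust, THF, rt) then effects the established epoxide opening and 5-exo-dig cyclisation onto the aryl alkyne with reductive termination. This gives the benzylidene tetrahydrofuran alcohol F5 with C8 trans to the C2 aryl group; its alkene geometry is immaterial. OsO4-catalysed dihydroxylation (NMO, acetone/H2O) from the face opposite the C8 hydroxymethyl group gives the triol F6 with the C5 hydroxyl cis to H1. PPTS in CH2Cl2 ionises the syringyl carbinol C6, and O7 closes ring B to the bis-silyl ether of fraxiresinol F7, which TBAF in THF converts into 14.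

Step 6. The carbenoid may be consumed by intramolecular aromatic substitution on the electron-rich syringyl ring, or by ylide formation at the epoxide oxygen, instead of O–H insertion. The fallback sets out from 10 and 5 and returns at 11. 10 is treated with aqueous HBr in Et2O at 0 °C to give the α-bromoketone F8. 5 is then etherified with F8 under Ag2O (CH2Cl2, 4 Å MS, dark), an Ag2O-assisted Williamson etherification that needs neither strong base nor carbenoid.

Step 3. The rate difference between the enantiomers may be too small, eroding the enantiomeric purity of the epoxy alcohol, or the sensitive aryl epoxy alcohol may be opened under the Ti(OiPr)4 conditions. The fallback sets out from 4 and returns at 5; it separates resolution and epoxidation. Immobilised Candida antarctica lipase B with vinyl acetate (MTBE, 30 °C) should acetylate the (R)-enantiomer to the acetate F9 and leave the (S)-alcohol F10 (Kazlauskas rule). Hydroxyl-directed epoxidation of F10 with VO(acac)2/TBHP (CH2Cl2, 0 °C), erythro-selective for a vinyl carbinol, then gives 5. The diastereoselectivity is a convenience only, because the oxirane carbon is planarised in step 8.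

Further compounds
F1 | step 8 | (2S)-2-{(R)-[4-(tert-butyldimethylsilyloxy)-3-methoxyphenyl](prop-2-yn-1-yloxy)methyl}oxirane | COc1cc([C@@H](OCC#C)[C@@H]2CO2)ccc1O[Si](C)(C)C(C)(C)C
F2 | step 8 | 4-iodo-2,6-dimethoxyphenol | COc1cc(I)cc(OC)c1O
F3 | step 8 | tert-butyl(4-iodo-2,6-dimethoxyphenoxy)dimethylsilane | COc1cc(I)cc(OC)c1O[Si](C)(C)C(C)(C)C
F4 | step 8 | (2S)-2-{(R)-[4-(tert-butyldimethylsilyloxy)-3-methoxyphenyl]({3-[4-(tert-butyldimethylsilyloxy)-3,5-dimethoxyphenyl]prop-2-yn-1-yl}oxy)methyl}oxirane | COc1cc([C@@H](OCC#Cc2cc(OC)c(O[Si](C)(C)C(C)(C)C)c(OC)c2)[C@@H]2CO2)ccc1O[Si](C)(C)C(C)(C)C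
F5 | step 8 | {(2S,3R)-2-[4-(tert-butyldimethylsilyloxy)-3-methoxyphenyl]-4-[4-(tert-butyldimethylsilyloxy)-3,5-dimethoxybenzylidene]tetrahydrofuran-3-yl}methanol (E/Z mixture) | COc1cc([C@H]2OCC(=Cc3cc(OC)c(O[Si](C)(C)C(C)(C)C)c(OC)c3)[C@@H]2CO)ccc1O[Si](C)(C)C(C)(C)C
F6 | step 8 | (3S,4R,5S)-5-[4-(tert-butyldimethylsilyloxy)-3-methoxyphenyl]-3-{[4-(tert-butyldimethylsilyloxy)-3,5-dimethoxyphenyl](hydroxy)methyl}-4-(hydroxymethyl)tetrahydrofuran-3-ol (both epimers at the benzylic carbinol) | COc1cc([C@H]2OC[C@](O)(C(O)c3cc(OC)c(O[Si](C)(C)C(C)(C)C)c(OC)c3)[C@@H]2CO)ccc1O[Si](C)(C)C(C)(C)C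
F7 | step 8 | 4,4'-bis-O-(tert-butyldimethylsilyl)fraxiresinol | COc1cc([C@H]2OC[C@]3(O)[C@@H](c4cc(OC)c(O[Si](C)(C)C(C)(C)C)c(OC)c4)OC[C@H]23)ccc1O[Si](C)(C)C(C)(C)C
F8 | step 6 | 1-bromo-3-[4-(tert-butyldimethylsilyloxy)-3,5-dimethoxyphenyl]propan-2-one | COc1cc(CC(=O)CBr)cc(OC)c1O[Si](C)(C)C(C)(C)C
F9 | step 3 | (R)-1-[4-(tert-butyldimethylsilyloxy)-3-methoxyphenyl]prop-2-en-1-yl acetate | COc1cc([C@H](OC(C)=O)C=C)ccc1O[Si](C)(C)C(C)(C)C
F10 | step 3 | (S)-1-[4-(tert-butyldimethylsilyloxy)-3-methoxyphenyl]prop-2-en-1-ol | COc1cc([C@@H](O)C=C)ccc1O[Si](C)(C)C(C)(C)C
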